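The flask held 0.30 M of solid substrate and 0.300 M of other conformer at 100 °C. Its target had read flat from 80.0 min to 300 min, and I had to say what time, removal or heat would add.

| setting | east | south-west | flask |
|---|---|---|---|
| solid substrate | 0.30 M | 0.15 M | 0.30 M |
| other conformer | 0.30 M | 0.30 M | 0.300 M |
| temperature | 100 °C | 95 °C | 100 °C |
| remark | the very flask that is asked about, followed so far | run made earlier |  |
| time |  |  | 6.0 h |

| east: time / min | east: target / % | south-west: time / min | south-west: target / % |
|---|---|---|---|
| 80.0 | 55.9 | 8.00 | 42.6 |
| 150 | 55.2 | 20.0 | 48.9 |
| 240 | 55.3 | 40.0 | 48.7 |
| 300 | 56.2 | 60.0 | 47.7 |

(readings scatter by 1 percentage point)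

- red: change nothing and wait 12 h more
- amber: at 6.0 h take out 90% of the target then present, then wait 12 h
- blue: at 6.0 h raise the temperature by 20 K, then wait 12 h

- given per volume of solution although it is solid: solid substrate
- removed target is counted in
- at the start none of the solid substrate is in solution

* target, in percent of the solid substrate and other conformer together first charged, at 6.0 h
* the remedy with the largest gain of target, or "none" below 2 percentage points (red / amber / blue / none)
* target present, with what was taken out counted in, in percent of the solid substrate and other conformer together first charged, after red
* target present, with what was taken out counted in, in percent of the solid substrate and other conformer together first charged, after amber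

I replaced the flat curve by one number:

P = 55.6%, error 0.5 percentage points

P is the plateau mean, the average of the readings on a flat stretch, and its error is the scatter over the root of their number.

Time: I checked what the mean hides by setting the later pair of readings against the earlier pair:

D = 0.2 points

This is less than the 1 point scatter of that difference, so I put now and red at P.

Removal: if target stood in balance with its isomers (thermodynamic control), what stayed in the flask would return to share P:

90% × P + P(1 − 90% × P) = 77.8%

If the feed had ended (kinetic control), amber would stay at P.

Heat: this turns on the same fork. The mean of the last readings of the south-west run was

S = 48.4%, error 0.58 points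

S lay 7.2 points below P, more than the error of P, at 95 °C and 0.15 M of solid substrate. The share in a first-order balance of isomers does not follow the charge, so under such a balance the temperature would have had to carry that gap. I leaned to an ended feed and to none, without proof.

The forecast gave 55.6%, 55.6% after red and 77.8% after amber, and chose amber: “I therefore read this as isomer equilibrium”. On amber it stood at the balance end of my fork, and I leaned to the other.

The flask gave 55.7%, 55.7% after red, 55.7% after amber and 55.7% after blue, so the best remedy was none.

    starting material → target (k = 0.522 min⁻¹, Ea = 97.0 kJ mol⁻¹)
    starting material ⇌ other conformer (K = 0.0580, k = 1.09 min⁻¹, Ea = 101 kJ mol⁻¹, ΔH = −50.0 kJ mol⁻¹)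
    solid substrate ⇌ starting material, rate k3*(cs3 - [starting material]) while solid is left; crystals form when [starting material] > cs3 (solubility = 0.120 M, k = 0.363 min⁻¹)
    other conformer → isomer of the product (k = 5.21 min⁻¹, Ea = 105 kJ mol⁻¹)
    2 starting material → self-condensation product (k = 0.594 M⁻¹ min⁻¹, Ea = 57.0 kJ mol⁻¹)
    (constants at 100 °C)

P lay within 0.5 points of the flask's 55.7%, and S of 48.4% stood beside the 48.1% of target that the south-west run held at the time of its last reading. In the flask, half of the turnover up to the asked time was done by 1.58 min in the reaction of other conformer to isomer of the product, by 4.59 min in the reaction of starting material to target and by 6.81 min in the dissolving of solid substrate. By 36.0 min solid substrate, starting material and other conformer stood at 0%, 0% and 0%, isomer of the product held 36.1%, self-condensation product 8.25%, and target 55.7%, still 55.7% at 3600 min.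

(All runs are simulated for substances that don't exist, noise included.)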